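**Plan**
1. Retrosynthesis: the tertiary alcohol is traced to a methallyl group (late Markovnikov hydration). The dihydropyran ring is then cut at O1–C2 together with the bond from the exocyclic CH2 on C2 to the enone β-carbon C6, giving alkenyl phenol 5 and β-bromo enone 19.
2. Bromo enone 19 goes back through a 2-methallyl-1,3-dione, an epoxy ketone and a Robinson enone to 2-methylcyclopentanone; phenol 5 goes back to a bromophenol and a homoallylic zinc reagent.
3. Forward ring order: cyclopentane (bought), carbocyclic six-membered ring (Michael/aldol), second angular methyl, 1,3-dione, bromo enone; the chroman ring is closed last, in the step that also joins the two halves.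
4. Enabling feature: chroman C2 is a fully substituted carbon bonded both to ring oxygen O1 and to a CH2 that sits on the β-carbon of the cyclohexenone ring. Syn-oxypalladation of a 1,1-disubstituted alkene therefore leaves an alkylpalladium without β-hydrogen, which can only couple with the alkenyl group delivered from C6–Br.
5. Stereochemistry: the ring-fusion carbon next to the ketone comes from an (S)-1-phenylethylamine-controlled Michael addition; the other ring-fusion carbon from cuprate addition cis to the first angular methyl; C2 from the chiral phosphoramidite ligand in the ring-closing step.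

Key step: step 11

Assumption: the ketimine of 2-methylcyclopentanone is taken to follow the facial sense known for the 2-methylcyclohexanone ketimine, so that (S)-1-phenylethylamine leads to (R)-11; epoxide 15 is drawn as the epimer expected from attack on the convex face, and either epimer gives 16.

**Step 1**
Reactants: 1 4-methoxy-2-methylphenol
Product: 2 2-bromo-4-methoxy-6-methylphenol
Conditions: NBS, i-Pr2NH (cat.), CH2Cl2, 0 °C
Reagents that add atoms: N-bromosuccinimide, O=C1CCC(=O)N1Br
Why: Electrophilic aromatic bromination, in which the hydroxyl group is the strongest director, its para position is blocked by OMe and one ortho position by CH3, so bromine enters the remaining ortho carbon.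

**Step 2**
Reactants: 2 2-bromo-4-methoxy-6-methylphenol; 3 4-bromo-2-methylbut-1-ene
Product: 5 4-methoxy-2-methyl-6-(3-methylbut-3-en-1-yl)phenol, via alkylzinc bromide 4 (not isolated)
Conditions: 3, Zn dust, LiCl, THF, 40 °C; then 2, Pd(OAc)2 (2 mol %), SPhos (4 mol %), THF, 25 °C, slow addition
Reagents that add atoms: none
Why: Negishi C(sp2)–C(sp3) coupling, in which the primary alkylzinc bromide transmetallates to the arylpalladium bromide formed from 2, the bulky biarylphosphine makes reductive elimination faster than β-hydride elimination, and the weakly basic organozinc under slow addition tolerates the free phenol.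

**Step 3**
Reactants: 6 2-methylcyclopentanone (racemic); 7 (S)-1-phenylethylamine; 8 methyl vinyl ketone
Product: 11 (R)-2-methyl-2-(3-oxobutyl)cyclopentan-1-one, via ketimine 9 (not isolated), via Michael adduct imine 10 (not isolated)
Conditions: 7, TsOH (cat.), toluene, reflux (Dean–Stark); then 8, THF, 25 °C; then 20% aq AcOH, 25 °C
Reagents that add atoms: water, O
Why: Asymmetric Michael addition of a chiral ketimine through its more substituted secondary enamine tautomer (first half of a Robinson annulation), in which the enone is attacked in a compact aza-ene-like transition state on the face anti to the phenyl group of the auxiliary, setting the quaternary carbon as R before aqueous acid frees ketone and amine.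

**Step 4**
Reactants: 11 (R)-2-methyl-2-(3-oxobutyl)cyclopentan-1-one
Product: 12 (R)-7a-methyl-1,2,3,6,7,7a-hexahydro-5H-inden-5-one
Conditions: KOH, MeOH, 25 → 65 °C
Reagents that add atoms: none
Why: Intramolecular aldol condensation (second half of the Robinson annulation), in which only the methyl-ketone enolate can close a six-membered ring onto the cyclopentanone carbonyl, dehydration gives the conjugated enone, and the quaternary stereocentre has no hydrogen and cannot epimerise.

**Step 5**
Reactants: 12 (R)-7a-methyl-1,2,3,6,7,7a-hexahydro-5H-inden-5-one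
Product: 13 (3aS,7aR)-3a,7a-dimethyloctahydro-5H-inden-5-one (cis-fused, angular methyls cis)
Conditions: Me2CuLi (from MeLi and CuI), BF3·OEt2, Et2O, −78 → −20 °C; aq NH4Cl
Reagents that add atoms: lithium dimethylcuprate, [Li+].C[Cu-]C
Why: Conjugate addition of a Gilman cuprate to a β,β-disubstituted enone under Lewis-acid activation, in which methyl is delivered to C3a on the face that gives the cis-fused hydrindanone (the known preference of angularly methylated bicyclic enones, as in the cis-9,10-dimethyldecalone series), setting the second quaternary centre cis to the first.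

**Step 6**
Reactants: 13 (3aS,7aR)-3a,7a-dimethyloctahydro-5H-inden-5-one
Product: 14 (3aS,7aR)-3a,7a-dimethyl-1,2,3,3a,4,7a-hexahydro-5H-inden-5-one
Conditions: IBX (2.5 equiv), PhF/DMSO, 75 °C
Reagents that add atoms: none
Why: Dehydrogenation of a ketone with 2-iodoxybenzoic acid, in which only the C6–C7 side has both α- and β-hydrogens because C3a is quaternary, so a single enone can form and the two quaternary carbons block further desaturation.

**Step 7**
Reactants: 14 (3aS,7aR)-3a,7a-dimethyl-1,2,3,3a,4,7a-hexahydro-5H-inden-5-one
Product: 15 cis-fused 6,7-epoxy-3a,7a-dimethyloctahydro-5H-inden-5-one (oxirane cis to the angular methyls)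
Conditions: 30% aq H2O2, NaOH, MeOH, 0 °C
Reagents that add atoms: hydrogen peroxide, OO
Why: Weitz–Scheffer nucleophilic epoxidation, in which hydroperoxide adds to C7 of the enone and the enolate closes on oxygen, the two new stereocentres being of no consequence because step 8 erases them.

**Step 8**
Reactants: 15 cis-fused 6,7-epoxy-3a,7a-dimethyloctahydro-5H-inden-5-one
Product: 16 (3aS,7aS)-3a,7a-dimethylhexahydro-1H-indene-4,6(5H)-dione (renumbered: C4 is the carbonyl next to the Michael-derived quaternary carbon C3a, C6 the former C5)
Conditions: Pd(PPh3)4 (5 mol %), 1,2-bis(diphenylphosphino)ethane (5 mol %), toluene, 100 °C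
Reagents that add atoms: none
Why: Isomerisation of an α,β-epoxy ketone to a β-diketone catalysed by zerovalent palladium, in which Pd(PPh3)4 opens the Cα–O bond to an alkoxy palladium enolate, β-hydride elimination from the carbinol C–H and reductive elimination give the 1,3-dione, and the ring-fusion centres are untouched.

**Step 9**
Reactants: 16 (3aS,7aS)-3a,7a-dimethylhexahydro-1H-indene-4,6(5H)-dione; 17 2-methylallyl acetate
Product: 18 (3aS,7aS)-6-hydroxy-3a,7a-dimethyl-5-(2-methylprop-2-en-1-yl)-1,2,3,3a,7,7a-hexahydro-4H-inden-4-one (enol tautomer of the 5-methallyl-4,6-dione)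
Conditions: Pd(PPh3)4 (3 mol %), Et3N, THF, 50 °C
Reagents that add atoms: none
Why: Tsuji–Trost allylation, in which the soft enolate of the 1,3-dione attacks the π-methallyl complex of palladium at carbon and any O-allyl enol ether re-ionises under the same catalyst and funnels to the C-allylated product.

**Step 10**
Reactants: 18 (3aS,7aS)-6-hydroxy-3a,7a-dimethyl-5-(2-methylprop-2-en-1-yl)-1,2,3,3a,7,7a-hexahydro-4H-inden-4-one
Product: 19 (3aS,7aS)-6-bromo-3a,7a-dimethyl-5-(2-methylprop-2-en-1-yl)-1,2,3,3a,7,7a-hexahydro-4H-inden-4-one
Conditions: Ph3PBr2 (preformed), Et3N, CH2Cl2, 0 → 25 °C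
Reagents that add atoms: dibromotriphenylphosphorane, BrP(Br)(c1ccccc1)(c1ccccc1)c1ccccc1
Why: Deoxybromination of a 1,3-dione through its enol oxyphosphonium salt (addition–elimination of bromide), in which bromide attacks C6, flanked by a CH2, far faster than the neopentyl-type C4 next to quaternary C3a, so the ketone stays at C4 and the bromide sits on C6.

**Step 11**
Reactants: 5 4-methoxy-2-methyl-6-(3-methylbut-3-en-1-yl)phenol; 19 (3aS,7aS)-6-bromo-3a,7a-dimethyl-5-(2-methylprop-2-en-1-yl)-1,2,3,3a,7,7a-hexahydro-4H-inden-4-one
Product: 20 (3aS,7aS)-6-{[(2R)-6-methoxy-2,8-dimethyl-3,4-dihydro-2H-chromen-2-yl]methyl}-3a,7a-dimethyl-5-(2-methylprop-2-en-1-yl)-1,2,3,3a,7,7a-hexahydro-4H-inden-4-one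
Conditions: Pd2(dba)3 (2.5 mol %), (S)-Siphos-PE (7.5 mol %), Cs2CO3, toluene, 90 °C
Reagents that add atoms: none
Why: Proposed new method: zerovalent palladium inserts into the C6–Br bond of 19, the caesium phenoxide of 5 displaces bromide to give LPd(alkenyl)(OAr), and the tethered 1,1-disubstituted alkene inserts syn into the Pd–O bond so that O1–C2 forms and palladium is left on the exocyclic CH2; because C2 is then fully substituted this alkylpalladium has no β-hydrogen, and C(sp3)–C(sp2) reductive elimination joins the CH2 to C6 of the enone. The closest known reaction type is the palladium-catalysed alkene carboetherification of 2-(but-3-enyl)phenols with aryl and alkenyl bromides that gives 2-substituted and 2,2-disubstituted chromans, together with the Siphos-PE-controlled carboamination that forms 2,2-disubstituted N-heterocycles; what is new is ligand control of an oxygen-bearing quaternary centre and a β-bromo enone as the electrophile. The dihydropyran ring closes in the 6-exo-trig mode (phenoxide oxygen onto the internal alkene carbon, palladium on the exocyclic carbon). The new stereocentre C2 is set in the insertion step by the chiral phosphoramidite alone, since the two ring-fusion stereocentres of 19 lie five bonds away and cannot bias the alkene face; the ligand antipode is taken should a first run favour the 2S epimer. The step needs chemoselectivity for insertion over direct C–O reductive elimination or addition–elimination of phenoxide at C6, which the two ortho substituents of the phenoxide, the tetrasubstituted C6 and the weak carbonate base should secure; the methallyl alkene of 19 is spared because its insertion would have to be 4-exo or 5-endo.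

**Step 12**
Reactants: 20 (3aS,7aS)-6-{[(2R)-6-methoxy-2,8-dimethyl-3,4-dihydro-2H-chromen-2-yl]methyl}-3a,7a-dimethyl-5-(2-methylprop-2-en-1-yl)-1,2,3,3a,7,7a-hexahydro-4H-inden-4-one
Product: 21 (3aS,7aS)-5-(2-hydroxy-2-methylpropyl)-6-{[(2R)-6-methoxy-2,8-dimethyl-3,4-dihydro-2H-chromen-2-yl]methyl}-3a,7a-dimethyl-1,2,3,3a,7,7a-hexahydro-4H-inden-4-one
Conditions: Co(acac)2 (20 mol %), PhSiH3, O2 (1 atm), i-PrOH/THF, 25 °C
Reagents that add atoms: dioxygen, O=O
Why: Mukaiyama hydration (cobalt hydride hydrogen-atom transfer to the alkene, capture of the tertiary radical by O2 and reduction of the peroxide by the silane), in which Markovnikov selectivity is inherent, the electron-rich 1,1-disubstituted alkene reacts while the electron-poor tetrasubstituted enone does not, and no stereocentre is formed or touched.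

**Compound list**
1 | 4-methoxy-2-methylphenol | COc1ccc(O)c(C)c1 | starting material
2 | 2-bromo-4-methoxy-6-methylphenol | COc1cc(C)c(O)c(Br)c1 | intermediate
3 | 4-bromo-2-methylbut-1-ene | C=C(C)CCBr | starting material
4 | (3-methylbut-3-en-1-yl)zinc bromide | C=C(C)CC[Zn]Br | intermediate
5 | 4-methoxy-2-methyl-6-(3-methylbut-3-en-1-yl)phenol | COc1cc(C)c(O)c(CCC(C)=C)c1 | intermediate
6 | 2-methylcyclopentanone (racemic) | CC1CCCC1=O | starting material
7 | (S)-1-phenylethylamine | C[C@H](N)c1ccccc1 | starting material
8 | methyl vinyl ketone | C=CC(C)=O | starting material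
9 | N-[(S)-1-phenylethyl] ketimine of 2-methylcyclopentanone (ring carbon equilibrating through the enamine) | CC1CCCC1=N[C@@H](C)c1ccccc1 | intermediate
10 | N-[(S)-1-phenylethyl] ketimine of (R)-2-methyl-2-(3-oxobutyl)cyclopentanone | CC(=O)CC[C@@]1(C)CCCC1=N[C@@H](C)c1ccccc1 | intermediate
11 | (R)-2-methyl-2-(3-oxobutyl)cyclopentan-1-one | CC(=O)CC[C@@]1(C)CCCC1=O | intermediate
12 | (R)-7a-methyl-1,2,3,6,7,7a-hexahydro-5H-inden-5-one | O=C1CC[C@@]2(C)CCCC2=C1 | intermediate
13 | (3aS,7aR)-3a,7a-dimethyloctahydro-5H-inden-5-one | O=C1CC[C@@]2(C)CCC[C@@]2(C)C1 | intermediate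
14 | (3aS,7aR)-3a,7a-dimethyl-1,2,3,3a,4,7a-hexahydro-5H-inden-5-one | O=C1C=C[C@@]2(C)CCC[C@@]2(C)C1 | intermediate
15 | cis-fused 6,7-epoxy-3a,7a-dimethyloctahydro-5H-inden-5-one (oxirane cis to the angular methyls) | O=C1[C@@H]2O[C@@H]2[C@@]3(C)CCC[C@@]3(C)C1 | intermediate
16 | (3aS,7aS)-3a,7a-dimethylhexahydro-1H-indene-4,6(5H)-dione | O=C1CC(=O)[C@@]2(C)CCC[C@@]2(C)C1 | intermediate
17 | 2-methylallyl acetate | CC(=C)COC(C)=O | starting material
18 | (3aS,7aS)-6-hydroxy-3a,7a-dimethyl-5-(2-methylprop-2-en-1-yl)-1,2,3,3a,7,7a-hexahydro-4H-inden-4-one (enol form) | OC1=C(CC(C)=C)C(=O)[C@@]2(C)CCC[C@@]2(C)C1 | intermediate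
19 | (3aS,7aS)-6-bromo-3a,7a-dimethyl-5-(2-methylprop-2-en-1-yl)-1,2,3,3a,7,7a-hexahydro-4H-inden-4-one | BrC1=C(CC(C)=C)C(=O)[C@@]2(C)CCC[C@@]2(C)C1 | intermediate
20 | (3aS,7aS)-6-{[(2R)-6-methoxy-2,8-dimethyl-3,4-dihydro-2H-chromen-2-yl]methyl}-3a,7a-dimethyl-5-(2-methylprop-2-en-1-yl)-1,2,3,3a,7,7a-hexahydro-4H-inden-4-one | COc1cc(C)c2c(c1)CC[C@](C)(CC1=C(CC(C)=C)C(=O)[C@@]3(C)CCC[C@@]3(C)C1)O2 | intermediate
21 | (3aS,7aS)-5-(2-hydroxy-2-methylpropyl)-6-{[(2R)-6-methoxy-2,8-dimethyl-3,4-dihydro-2H-chromen-2-yl]methyl}-3a,7a-dimethyl-1,2,3,3a,7,7a-hexahydro-4H-inden-4-one | COc1cc(C)c2c(c1)CC[C@](C)(CC1=C(CC(C)(C)O)C(=O)[C@@]3(C)CCC[C@@]3(C)C1)O2 | target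

**Totals**
Total step count: 12. Longest linear sequence: 10 steps (steps 3 to 12); steps 1 and 2 form the second branch.

**Steps most likely to fail**

1. Step 11 (proposed new method). What may go wrong: insufficient facial discrimination when the alkene inserts into the Pd–O bond, giving both C2 epimers, or diversion of LPd(alkenyl)(OAr) into direct O-alkenylation of the phenoxide. The fallback uses known chemistry only, sets out from 5 and 19 and comes back at 20. Phenol 5 is cyclised by the enantioselective domino Wacker cyclisation/methoxycarbonylation of divalent palladium (Pd(OCOCF3)2, Bn-BOXAX in the enantiomer that gives 2R, p-benzoquinone, CO, MeOH, 25 °C) to methyl 2-[(2R)-6-methoxy-2,8-dimethyl-3,4-dihydro-2H-chromen-2-yl]acetate F1. Saponification (LiOH, THF/H2O) gives 2-[(2R)-6-methoxy-2,8-dimethyl-3,4-dihydro-2H-chromen-2-yl]acetic acid F2, and N-hydroxyphthalimide with N,N′-diisopropylcarbodiimide gives the redox-active 1,3-dioxoisoindolin-2-yl 2-[(2R)-6-methoxy-2,8-dimethyl-3,4-dihydro-2H-chromen-2-yl]acetate F3. Nickel-catalysed reductive decarboxylative alkenylation of F3 with bromo enone 19 (NiBr2(dme), 4,4′-di-tert-butyl-2,2′-bipyridine, Zn, DMA, 25 °C) then couples the chroman-2-ylmethyl radical to C6 and gives 20. C2 is set by the BOXAX ligand and is not touched in the radical step; the chroman is still the last ring to be closed.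

2. Step 10. What may go wrong: loss of regiocontrol between the two dione oxygens, or hydrobromination of the methallyl alkene by liberated HBr. The fallback sets out from 18 and comes back at 20. Kinetic O-sulfonylation (Tf2O, Et3N, CH2Cl2, −78 °C) at the less hindered oxygen, remote from quaternary C3a, gives (3aS,7aS)-3a,7a-dimethyl-5-(2-methylprop-2-en-1-yl)-4-oxo-2,3,3a,4,7,7a-hexahydro-1H-inden-6-yl trifluoromethanesulfonate F4 under acid-free conditions. F4 then takes the place of 19 in step 11, under the same conditions, to give 20.

3. Step 8. What may go wrong: the hindered epoxide carbon next to the quaternary centre resists opening by Pd(PPh3)4, or deoxygenation back to the enone outruns the hydride shift. The fallback sets out from 15 and comes back at 16. Reductive cleavage of the Cα–O bond with SmI2 (THF/MeOH, −90 °C) gives cis-fused 7-hydroxy-3a,7a-dimethyloctahydro-5H-inden-5-one F5, and oxidation with Dess–Martin periodinane (CH2Cl2, 25 °C) gives dione 16.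

**Further compounds**
F1 | step 11 | methyl 2-[(2R)-6-methoxy-2,8-dimethyl-3,4-dihydro-2H-chromen-2-yl]acetate | COC(=O)C[C@@]1(C)CCc2cc(OC)cc(C)c2O1
F2 | step 11 | 2-[(2R)-6-methoxy-2,8-dimethyl-3,4-dihydro-2H-chromen-2-yl]acetic acid | OC(=O)C[C@@]1(C)CCc2cc(OC)cc(C)c2O1
F3 | step 11 | 1,3-dioxoisoindolin-2-yl 2-[(2R)-6-methoxy-2,8-dimethyl-3,4-dihydro-2H-chromen-2-yl]acetate | O=C(C[C@@]1(C)CCc2cc(OC)cc(C)c2O1)ON1C(=O)c2ccccc2C1=O
F4 | step 10 | (3aS,7aS)-3a,7a-dimethyl-5-(2-methylprop-2-en-1-yl)-4-oxo-2,3,3a,4,7,7a-hexahydro-1H-inden-6-yl trifluoromethanesulfonate | O=S(=O)(OC1=C(CC(C)=C)C(=O)[C@@]2(C)CCC[C@@]2(C)C1)C(F)(F)F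
F5 | step 8 | cis-fused 7-hydroxy-3a,7a-dimethyloctahydro-5H-inden-5-one (hydroxyl cis to the angular methyls) | O=C1C[C@H](O)[C@@]2(C)CCC[C@@]2(C)C1
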